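1. E is not read, but it follows from the balance: whatever of Q and L has gone and is not Z is E.

| flask | Q | L | X | D | remark | time |
|---|---|---|---|---|---|---|
| elm | 0.50 M | 0.50 M | 1 M | 0.29 mM | the very flask that is asked about, followed so far |  |
| cedar | 0.50 M | 0.50 M | 0.50 M | 0.29 mM | run made earlier |  |
| flask | 0.50 M | 0.50 M | 1.00 M | 0.29 mM |  | 30 min |



- elm (time / min: Q / %, L / %, Z / %): 0.833: 45.8, 47.0, 4.6; 2.00: 43.9, 44.4, 8.4; 4.00: 41.6, 41.7, 11.8; 6.00: 40.8, 41.1, 12.8
- cedar (time / min: Q / %, L / %, Z / %): 1.00: 47.9, 48.1, 3.7; 2.00: 47.2, 47.7, 4.2; 5.00: 45.5, 45.5, 6.2; 12.0: 45.2, 44.7, 6.9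

(each reading ± 0.5 percentage points)



- part of the Q and L charged together that has reacted at 30 min
- excess of Z over E in the product at 30 min
- excess of L over Q among what is left of the two at 30 min



- D is single-handed; Q and L are mirror images of each other, charged as a racemate, each of them at the stated concentration
- steps under discussion: X + D + Q -> D + Z; X + D + L -> D + E; Q <-> L; D -> G; X <-> J; Z <-> E
- an excess is below zero if the other one leads



2. At one moment, Z forms against E as k[X][D][Q] against k'[X][D][L], with a different constant in each. [X] and [D] cancel, and the last elm readings put [Q] at 40.8% and [L] at 41.1%. With these nearly equal, fresh product keeps one ratio, the selectivity factor. A fall in the product excess therefore has to come after formation, through Z ⇌ E. Call the fraction of that excess lost per minute the fade.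

3. First way: elm holds 18.1% of product at 6.00 min, with excess 41.4%. Cedar holds 10.1% at 12.0 min, with excess 36.6%. [X] is higher in elm than in cedar but cancels from the ratio, so the two excesses can be compared, and this gives a fade of 0.0205 min⁻¹, the fraction of the excess lost per minute.

4. Second way: within cedar, 5.00 min shows 9.00% of product, with excess 37.8%. The fade is then 0.00439 min⁻¹, slower than the first.

5. The second way cheats: cedar gained 1.1 percentage points of fresh product between those readings, which props up the later excess. This reckoning therefore takes the first way and carries elm's excess to 30 min: 25.3%. That figure is weak, since cedar's E of 3.20% is a difference of 3 readings, each good to 0.5 points.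

6. The forecast gives c 19.5%, eP 40% and eS 0%, and differs from this reckoning on eP: “no evident product racemization”.

The flask gives c 20.0%, eP 31.2% and eS 0%.

    X + D + Q → D + Z (k = 8.33 M⁻² s⁻¹)
    X + D + L → D + E (k = 2.98 M⁻² s⁻¹)
    Q ⇌ L (k = 0.0276 s⁻¹)
    D → G (k = 0.00579 s⁻¹)
    X ⇌ J (K = 0.583, k = 8.95 × 10⁻⁴ s⁻¹)
    Z ⇌ E (k = 1.23 × 10⁻⁴ s⁻¹)

The eP of 31.2% lies below the forecast and above the reckoned 25.3%, and Z ⇌ E has a relaxation half-life of 47.0 min. A neighbouring flask differs by its charge of D, 0.0012 M against 0.29 mM. [D] cancels from the ratio in step 2, so with the same fade and the same 30 min the reckoning again gives 25.3%. That neighbour reacts to c 50.4% against 20.0%, and its eP stands at 30.0%.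

(The numbers in the tables are simulated with made-up constants.)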